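**Assumption:** the target (2,5,6-tribromo-1-methyl-1H-indole-3-carbaldehyde) has no stereocentre, so there is no enantiomer to control. The only stereo-element on the route is the E/Z geometry of enol ether 4, which is erased in step 2.

**Retrosynthetic overview**
1. Target 7 ⇐ 2-bromo-1-methylindole-3-carbaldehyde 6 by late electrophilic 5,6-dibromination of the benzo ring.
2. 6 ⇐ enol ether 4 by POBr3 bromo-aromatisation (lactam C=O → C2–Br, enol ether → CHO).
3. 4 ⇐ 1-methylisatin 1 + formyl-anion ylide 3 (from phosphonium salt 2). The C3–CHO bond joins the isatin C3 ketone carbon and a formyl carbon, both normally electrophilic.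
4. No ring is formed: the bicycle is bought intact in 1, and the pyrrole ring becomes aromatic in step 2.

**Step 1**
Reactants: 1 1-methylisatin (1-methylindoline-2,3-dione); 2 (methoxymethyl)triphenylphosphonium chloride
Product: 4 3-(methoxymethylene)-1-methylindolin-2-one (E/Z mixture), via methoxymethylenetriphenylphosphorane 3 (not isolated)
Conditions: 2 (1.3 equiv), KHMDS (1.25 equiv), THF, 0 °C, 30 min; ylide solution added to 1 in THF at −78 °C → rt, 3 h; Et3N-deactivated silica
Reagents that add atoms: none
Why: Wittig olefination with the formyl-anion (d1) ylide takes place at the ketone-like C3 carbonyl of the isatin rather than at the lactam C2, giving the enol ether of 3-formyloxindole at the correct oxidation level, and the E/Z ratio is irrelevant because the geometry disappears in step 2.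

**Step 2**
Reactants: 4 3-(methoxymethylene)-1-methylindolin-2-one
Product: 6 2-bromo-1-methyl-1H-indole-3-carbaldehyde, via 2-bromo-3-(methoxymethylidene)-1-methyl-3H-indol-1-ium bromide 5 (not isolated)
Conditions: POBr3 (2.0 equiv), ClCH2CH2Cl, 80 °C, 3 h; then ice–water
Reagents that add atoms: phosphorus oxybromide, O=P(Br)(Br)Br
Why: Proposed new method: POBr3 O-phosphorylates the electron-rich (vinylogous carbonate) lactam oxygen, bromide adds at C2 and expels dibromophosphate to aromatise to 5, and bromide then removes the O-methyl group by SN2 (MeBr) to unmask the aldehyde, the closest known reactions being the Vilsmeier–Haack–Arnold bromoformylation of oxindoles (same sequence on the 3-aminomethylene oxindole) and the POCl3 conversion of 3-acyloxindoles into 2-chloro-3-acylindoles.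

**Step 3**
Reactants: 6 2-bromo-1-methyl-1H-indole-3-carbaldehyde
Product: 7 2,5,6-tribromo-1-methyl-1H-indole-3-carbaldehyde
Conditions: Br2 (2.3 equiv), AcOH, rt → 50 °C, 16 h; aq. Na2S2O3; recrystallisation
Reagents that add atoms: bromine, BrBr
Why: Electrophilic aromatic bromination, in which C2 and C3 are blocked, the pyrrole ring is deactivated by the vinylogous-amide aldehyde, C5 (para to N) and C6 (para to C3a, conjugated to N through C2=C3) are the activated benzo positions, and C4 and C7 are shielded by the peri CHO and N-Me groups, as in the known 5,6-dibromination of indole-3-carboxylates and -carbaldehydes.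

**Compound list**
1 | 1-methylisatin (1-methylindoline-2,3-dione) | CN1C(=O)C(=O)c2ccccc21 | starting material
2 | (methoxymethyl)triphenylphosphonium chloride | COC[P+](c1ccccc1)(c1ccccc1)c1ccccc1.[Cl-] | starting material
3 | methoxymethylenetriphenylphosphorane | COC=P(c1ccccc1)(c1ccccc1)c1ccccc1 | intermediate
4 | 3-(methoxymethylene)-1-methylindolin-2-one (E/Z mixture, geometry not specified) | COC=C1C(=O)N(C)c2ccccc21 | intermediate
5 | 2-bromo-3-(methoxymethylidene)-1-methyl-3H-indol-1-ium bromide | C[N+]1=C(Br)C(=COC)c2ccccc21.[Br-] | intermediate
6 | 2-bromo-1-methyl-1H-indole-3-carbaldehyde | Cn1c(Br)c(C=O)c2ccccc21 | intermediate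
7 | 2,5,6-tribromo-1-methyl-1H-indole-3-carbaldehyde | Cn1c(Br)c(C=O)c2cc(Br)c(Br)cc21 | target

**Total step count:** 3. **Longest linear sequence:** 3.

**Steps most likely to fail, with fallbacks**

Step 2 is the riskiest, because the direct bromo-aromatisation of an enol ether has no exact precedent and 4 may decompose or fail to demethylate. The fallback sets out from 4 and comes back at 6. Compound 4 is stirred with dimethylamine (2 M in THF, rt), which exchanges OMe for NMe2 by addition–elimination and gives 3-[(dimethylamino)methylene]-1-methylindolin-2-one F3, the intermediate of the classical oxindole haloformylation. POBr3 in CHCl3 (0 °C → reflux) converts it into N-[(2-bromo-1-methyl-1H-indol-3-yl)methylidene]-N-methylmethanaminium bromide F4, and aqueous NaOAc hydrolyses this iminium salt to 6.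

Step 3 is next, because the 5,6-selectivity rests on analogy with 3-acylindoles lacking the 2-bromine, and the reaction may stall at a monobromide or give regioisomers. The fallback sets out from ylide 3 (made from 2 as in step 1) and comes back at 7, with the bromine pattern bought in instead of installed late. Purchased 5,6-dibromoisatin is N-methylated (MeI, K2CO3, DMF) to 5,6-dibromo-1-methylindoline-2,3-dione F5. Wittig reaction with 3 under the step 1 conditions gives 5,6-dibromo-3-(methoxymethylene)-1-methylindolin-2-one F6. POBr3 under the step 2 conditions then leads through 2,5,6-tribromo-3-(methoxymethylidene)-1-methyl-3H-indol-1-ium bromide F7 to 7.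

Step 1 is third, because the basic, non-stabilised ylide may open the isatin lactam or add to the product. The fallback sets out from 1 and comes back at 4, keeping a carbanionic one-carbon reagent at the C3 ketone. Corey–Chaykovsky epoxidation (trimethylsulfoxonium iodide, NaH, DMF, rt) gives (±)-1-methylspiro[indoline-3,2'-oxiran]-2-one F1. BF3·OEt2 (CH2Cl2, −20 °C) induces a Meinwald rearrangement (opening at benzylic C3, 1,2-hydride shift) to 3-(hydroxymethylene)-1-methylindolin-2-one F2, the enol form of the 3-formyl oxindole. Acid-catalysed enol etherification (MeOH, cat. TsOH, reflux, molecular sieves) converts it into 4.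

**Further compounds**
F1 | step 1 | (±)-1-methylspiro[indoline-3,2'-oxiran]-2-one (racemic) | CN1C(=O)C2(CO2)c2ccccc21
F2 | step 1 | 3-(hydroxymethylene)-1-methylindolin-2-one | CN1C(=O)C(=CO)c2ccccc21
F3 | step 2 | 3-[(dimethylamino)methylene]-1-methylindolin-2-one | CN(C)C=C1C(=O)N(C)c2ccccc21
F4 | step 2 | N-[(2-bromo-1-methyl-1H-indol-3-yl)methylidene]-N-methylmethanaminium bromide | C[N+](C)=Cc1c(Br)n(C)c2ccccc12.[Br-]
F5 | step 3 | 5,6-dibromo-1-methylindoline-2,3-dione | CN1C(=O)C(=O)c2cc(Br)c(Br)cc21
F6 | step 3 | 5,6-dibromo-3-(methoxymethylene)-1-methylindolin-2-one (E/Z mixture) | COC=C1C(=O)N(C)c2cc(Br)c(Br)cc21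
F7 | step 3 | 2,5,6-tribromo-3-(methoxymethylidene)-1-methyl-3H-indol-1-ium bromide | C[N+]1=C(Br)C(=COC)c2cc(Br)c(Br)cc21.[Br-]
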